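Remark on the chemistry: the target has no stereocentre and no alkene geometry. The furan atoms are numbered O1, C2 (acetate arm), C3, C4, C5 (hexadecyl chain) throughout.

## Analysis of the target

Target 7, methyl 2-(5-hexadecylfuran-2-yl)acetate (C23H40O3), is a single furan ring (O1, C2, C3, C4, C5) with a CH2CO2Me arm at C2 and an unbranched sixteen-carbon chain at C5; C3 and C4 are unsubstituted CH. There is no stereocentre, so nothing has to be controlled in space. The sensitive groups are the electron-rich 2,5-dialkylfuran (opened by acid to a 1,4-diketone, destroyed by oxidants, attacked by electrophiles at C3 and C4), the acidic methylene between ring and ester, and the methyl ester. The two oxygen-bearing ring carbons C2 and C5 stand in a 1,4-relationship, so C3 and C4 are each alpha to a latent carbonyl carbon: the C3–C4 bond joins two carbons of the same natural (donor) polarity. This bond, between the only two ring carbons without a substituent, is the feature on which the route is built. It cannot be made by enolate-plus-carbonyl logic, but it can be made if C3 becomes an acceptor through a diazo group (a carbene at copper) while C4 stays a donor as the terminal carbon of an acetylide. The remaining difficulty is economy: the two alpha substituents differ, the polar one is the more fragile, and the C16 chain makes every intermediate waxy and similar in polarity, so each avoided step and separation counts. A route that creates the ring and both substitution sites in one operation from two unbranched fragments therefore answers the real demands of this small molecule.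

## Retrosynthetic reasoning

First disconnection (ring, O1–C5). 7 is an isomer of the acyclic allenyl ketone 6 and of the alk-3-yn-1-one 5. Cutting O1–C5 and moving two hydrogens opens the furan to these chains with no change of oxidation level and no leaving group. Forward, the ketone oxygen of the β-keto ester (future O1) must add to the distal unsaturated carbon (future C5) and the ring must aromatise. The chain holds only this one ketone, so no other oxygen closure is possible.

Second disconnection (C3–C4, the strategic one). In 5 the bond between the propargylic CH2 (future C3) and the alkyne carbon (future C4) is cut. The cut falls between the two unsubstituted ring carbons, so both fragments are unbranched and functionalised only at their ends: the lipophilic C18 alkyne 2 and the C5 diazo ketone 4, which holds all three oxygens of the target. The like polarity of C3 and C4 is resolved by the diazo group: the diazo carbon of 4 becomes a carbene carbon at copper after its nitrogen has left, and the terminal carbon of 2 is a donor as a copper acetylide. The forward reaction must bond the carbene carbon to the terminal alkyne carbon only (this fixes the 2,5-pattern) and leave the triple bond itself untouched. The precursors are two acyclic compounds with no ring; the product has the complete skeleton.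

Third disconnection (4, acyl–diazo carbon bond). Cutting between the ketone carbon (future C2) and the diazo carbon (future C3) leads to the bought acid chloride 3 and a one-carbon diazoalkane nucleophile. The whole polar half of 7, including the CH2CO2Me arm and O1, then comes from one commercial C4 building block. The forward acylation must outrun loss of hydrogen chloride from 3.

Fourth disconnection (2, C(sp3)–C(sp) bond). Alkyne 2 is cut between the first chain carbon and the triple bond, giving primary bromide 1 and an acetylide anion as a C2 unit. The forward step is a plain SN2 alkylation. The two branches (1 to 2, 3 to 4) are one step each and meet in the key step.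

## Alternatives that were turned down

Alternative 1: the textbook route, two successive substitutions on a bought furan ring.
- Disconnection: the two exocyclic bonds, C5–chain and C2–CH2.
- Forward: alpha-lithiation of the unsubstituted ring and alkylation with 1 should give 2-hexadecylfuran A1. The acetate arm is then put on C5 either by an electrophilic ester-substituted carbon radical (from an iodoacetate or a xanthate) with oxidative rearomatisation, or by a second lithiation, opening of an epoxide to 2-(5-hexadecylfuran-2-yl)ethan-1-ol A2, oxidation and esterification.
- Turned down: the step from A1 to 7 is weak either way.
  - The 5-lithio derivative of A1 cannot be alkylated cleanly by a haloacetate (attack at the ester carbonyl, proton and halogen transfer). The polar variant therefore goes through A2 and needs an oxidation of a primary alcohol to the acid next to an electron-rich 2,5-dialkylfuran, the group that tolerates oxidants least, plus two more steps.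
  - The radical variant is one step, but 7 is as electron-rich as A1 and carries a doubly activated CH2, so over-reaction competes, conversion must be held low, and A1 and 7 must then be separated.
  - The sequence constructs nothing: ring and both alpha positions are bought, and the polarity relationship at C3–C4 is left unused.

Alternative 2: Stetter reaction, then Paal–Knorr closure.
- Disconnection: O1–C2 and O1–C5 (Paal–Knorr), and in the resulting 1,4-diketone the bond between the chain ketone carbon (future C5) and C4, by polarity reversal of an aldehyde.
- Forward: heptadecanal A3 (from 1 through its Grignard reagent and a formamide) and methyl 3-oxopent-4-enoate A4 react under a thiazolium-derived carbene to give methyl 3,6-dioxodocosanoate A5; acid-catalysed cyclodehydration then gives 7.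
- Turned down:
  - A4 is a vinyl ketone and a β-keto ester in one. It polymerises, adds to itself as a Michael donor under the basic conditions the carbene needs, and has to be made in two steps.
  - A5 has a second, base-driven ring closure: intramolecular aldol condensation of its C2 methylene with the C6 ketone to a cyclopentenone. The amine base of the Stetter step already opens this path, whereas the furan needs acid.
  - The count is five steps, and the ring is still closed at oxygen in the most conventional way.

Alternative 3: cross-metathesis across C3=C4.
- Disconnection: C3=C4 as an alkene by cross-metathesis, then O1–C2 by cyclodehydration.
- Forward: nonadec-1-en-3-ol A6 (vinyl Grignard addition to A3) and A4 are joined by a ruthenium alkylidene (second-generation Hoveyda–Grubbs catalyst) to the E-configured γ-hydroxy enone methyl (E)-6-hydroxy-3-oxodocos-4-enoate A7. Acid should then isomerise, cyclise and dehydrate A7 to 7.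
- Turned down: this was the closest rival, because it also makes C3–C4.
  - It depends on the same unstable A4, whose enolisable, chelating β-keto ester is a poor partner for the ruthenium catalyst.
  - Metathesis gives the E alkene, which cannot reach its own ketone until it has been isomerised. The acid that does this also offers A7 loss of water to a dienone and the enol chemistry of its β-keto ester.
  - It needs five steps from 1 and a precious-metal catalyst for a bond that the chosen route forms with CuI.

Key step: step 3

## Route

Step 1
Reactants: 1 1-bromohexadecane
Product: 2 octadec-1-yne
Conditions: LiC≡CH·H2NCH2CH2NH2 (1.5 equiv), DMSO–THF, 10 °C to rt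
Reagents that add atoms: LiC≡CH·H2NCH2CH2NH2 (lithium acetylide–ethylenediamine complex), [Li+].[C-]#C.NCCN
Why: SN2 alkylation of an acetylide anion by an unhindered primary bromide in a dipolar aprotic medium; the diamine keeps the mono-anion in solution, which disfavours double alkylation, and the slim carbon nucleophile favours substitution over E2.

Step 2
Reactants: 3 methyl 3-chloro-3-oxopropanoate
Product: 4 methyl 4-diazo-3-oxobutanoate
Conditions: CH2N2 (3 equiv), Et2O, −10 to 0 °C, 3 added slowly to the CH2N2 solution
Reagents that add atoms: diazomethane, C=[N+]=[N-]
Why: Acylation of diazomethane by an acid chloride (first stage of the Arndt–Eistert sequence); a second equivalent of diazomethane takes up the hydrogen chloride so that the diazo ketone is not converted into a chloromethyl ketone, and low temperature, inverse addition and the absence of an amine base should keep 3 from losing hydrogen chloride to a ketene.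

Step 3
Reactants: 2 octadec-1-yne; 4 methyl 4-diazo-3-oxobutanoate
Product: 7 methyl 2-(5-hexadecylfuran-2-yl)acetate, via methyl 3-oxodocos-5-ynoate 5 (not isolated), via methyl 3-oxodocosa-4,5-dienoate 6 (not isolated)
Conditions: CuI (10 mol %), MeCN–THF (2:1), 25 °C, 4 added over 4 h; then Et3N (2 equiv), 65 °C
Reagents that add atoms: none
Why: CuI and the terminal C–H of 2 give the copper acetylide (C16H33C≡CCu), which takes up diazo ketone 4 as a copper carbene with loss of nitrogen; migration of the alkynyl group from copper to the carbene carbon makes the C3–C4 bond of the future furan, and protonation of the propargyl copper species releases alk-3-yn-1-one 5. This is the copper-catalysed cross-coupling of terminal alkynes with α-diazo carbonyl compounds (carbene migratory insertion), the closest known reaction type, applied here to an α-diazo ketone that carries an ester. Et3N then shifts a proton of the CH2 between alkyne and ketone to give the 1,2-allenyl ketone 6, and the ketone oxygen adds to the copper-activated terminal allene carbon in a 5-endo closure (5-endo-trig on the allene, 5-endo-dig if 5 cyclises directly) that forms O1–C5; proton shifts aromatise the ring, as in the known CuI/amine cycloisomerisation of alkynyl and allenyl ketones to 2,5-disubstituted furans. No stereocentre is formed, and the axial chirality of 6 disappears on aromatisation. The 2,5-pattern is secured by the mechanism, because only the terminal carbon of 2 can bond to the carbene carbon and the oxygen can then reach only the other alkyne carbon. Chemoselectivity at the carbene (acetylide capture against cyclopropenation, dimerisation and insertion into the enol O–H of the β-keto ester) should be secured by slow addition of 4 in a nitrile solvent, where the carbene forms at a copper centre that already carries the acetylide. Oxygen closure should win over carbon closure because attack of the methylene between ketone and ester on the alkyne would give a four-membered ring or a non-aromatic cyclopentenone, while every enol form of 5 and 6 delivers the same oxygen to the same carbon and ends in the aromatic furan.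

## Compound list

1 | 1-bromohexadecane | CCCCCCCCCCCCCCCCBr | starting material
2 | octadec-1-yne | CCCCCCCCCCCCCCCCC#C | intermediate
3 | methyl 3-chloro-3-oxopropanoate (methyl malonyl chloride) | COC(=O)CC(Cl)=O | starting material
4 | methyl 4-diazo-3-oxobutanoate | COC(=O)CC(=O)C=[N+]=[N-] | intermediate
5 | methyl 3-oxodocos-5-ynoate | CCCCCCCCCCCCCCCCC#CCC(=O)CC(=O)OC | intermediate
6 | methyl 3-oxodocosa-4,5-dienoate (racemic allene) | CCCCCCCCCCCCCCCCC=C=CC(=O)CC(=O)OC | intermediate
7 | methyl 2-(5-hexadecylfuran-2-yl)acetate | CCCCCCCCCCCCCCCCc1ccc(CC(=O)OC)o1 | target

## Step count and risks

Total step count: 3 (steps 1 and 2 run in parallel). Longest linear sequence: 2 steps (1 to 2 to 7, or 3 to 4 to 7).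

Step 3 (key step). The most likely failure is diversion of the copper carbene before it meets the acetylide:
- attack of the ester carbonyl oxygen of 4 on its own carbene carbon (a five-membered carbonyl ylide leading to a furan-3(2H)-one);
- carbene dimerisation or insertion into an enol O–H;
- protonolysis of the acetylide by the acidic β-keto ester, which slows the productive path.

In the second stage, amine-promoted intermolecular conjugate addition of the β-keto-ester methylene to the allenyl ketone may compete with the unimolecular ring closure.

The fallback uses no diazo compound and no carbene. It sets out from 2 and comes back to the route at 5:
- 2 is deprotonated with n-BuLi (THF, −78 °C) to octadec-1-yn-1-yllithium F1.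
- F1, activated with BF3·OEt2, should open methyl 2-(oxiran-2-yl)acetate at its terminal carbon (alkynylation of an epoxide, ester tolerated at −78 °C) to give racemic methyl 3-hydroxydocos-5-ynoate F2.
- Dess–Martin oxidation of F2 should give 5, here isolated.
- 5 should cyclise to 7 with catalytic ZnCl2 in CH2Cl2 at rt (5-endo-dig cycloisomerisation of alk-3-yn-1-ones).

C3–C4 is then made by a polar epoxide opening and the oxidation level is adjusted afterwards, at the price of three steps from 2 instead of one.

Step 2. The CH2 of 3 lies between two carbonyl groups, so dehydrochlorination of 3 by the basic diazomethane (ketene formation and oligomerisation) may consume the acid chloride. Methylation of the enol of 4 by excess reagent and acid-induced loss of the diazo group during purification are further losses.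

The fallback sets out from 3 and comes back at 4. The non-basic isocyanide N-isocyaniminotriphenylphosphorane should insert into the C–Cl bond of 3 to give methyl 4-chloro-3-oxo-4-[(triphenyl-λ5-phosphanylidene)hydrazinylidene]butanoate F3. F3 is hydrolysed in the same flask to the α-keto hydrazonoyl chloride methyl 4-chloro-4-hydrazinylidene-3-oxobutanoate F4, and dehydrochlorination of F4 with Et3N in CH2Cl2 should give 4. The diazo group is thus built from an isocyanide carbon and a hydrazone nitrogen pair, not delivered by a basic diazoalkane.

Step 1. Competing E2 elimination of hydrogen bromide from 1 by the basic acetylide, a second alkylation, and prototropic migration of the triple bond of 2 away from the chain end on long exposure to the basic amine medium would lower the amount and purity of 2.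

The fallback sets out from 1 and comes back at 2. Magnesium in THF should convert 1 into hexadecylmagnesium bromide F5, and formylation with DMF should give heptadecanal F6 (the aldehyde labelled A3 among the alternatives). Ohira–Bestmann homologation of F6 (dimethyl (1-diazo-2-oxopropyl)phosphonate, K2CO3, MeOH) should give 2. The terminal alkyne is then made by one-carbon homologation of an aldehyde, not by SN2 at the bromide.

## Further compounds

F1 | step 3 | octadec-1-yn-1-yllithium | [Li]C#CCCCCCCCCCCCCCCCC
F2 | step 3 | methyl 3-hydroxydocos-5-ynoate (racemic) | CCCCCCCCCCCCCCCCC#CCC(O)CC(=O)OC
F3 | step 2 | methyl 4-chloro-3-oxo-4-[(triphenyl-λ5-phosphanylidene)hydrazinylidene]butanoate | COC(=O)CC(=O)C(Cl)=NN=P(c1ccccc1)(c1ccccc1)c1ccccc1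
F4 | step 2 | methyl 4-chloro-4-hydrazinylidene-3-oxobutanoate | COC(=O)CC(=O)C(Cl)=NN
F5 | step 1 | hexadecylmagnesium bromide | CCCCCCCCCCCCCCCC[Mg]Br
F6 | step 1 | heptadecanal | CCCCCCCCCCCCCCCCC=O
A1 | alternative 1 | 2-hexadecylfuran | CCCCCCCCCCCCCCCCc1ccco1
A2 | alternative 1 | 2-(5-hexadecylfuran-2-yl)ethan-1-ol | CCCCCCCCCCCCCCCCc1ccc(CCO)o1
A3 | alternative 2 | heptadecanal | CCCCCCCCCCCCCCCCC=O
A4 | alternative 2 | methyl 3-oxopent-4-enoate | C=CC(=O)CC(=O)OC
A5 | alternative 2 | methyl 3,6-dioxodocosanoate | CCCCCCCCCCCCCCCCC(=O)CCC(=O)CC(=O)OC
A6 | alternative 3 | nonadec-1-en-3-ol (racemic) | CCCCCCCCCCCCCCCCC(O)C=C
A7 | alternative 3 | methyl (E)-6-hydroxy-3-oxodocos-4-enoate (racemic) | CCCCCCCCCCCCCCCCC(O)/C=C/C(=O)CC(=O)OC
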